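**Retrosynthetic overview**

- The target is (E)-1,7-bis(4-hydroxy-3-methoxyphenyl)hept-1-ene-3,5-dione; the chain is numbered C1 (alkene CH on ring A) to C7 (benzylic CH2 on ring B). The strategy rests on the C3/C5 1,3-dicarbonyl, whose C5 carbonyl lies between the C4 methylene and the saturated C6–C7 arm to ring B.
- C5–C6 is disconnected: C5 becomes the amide carbon of a MOM-protected feruloylacetic Weinreb amide (ring A, C1–C5), and C6–C7–ring B becomes a 2-arylethyl Grignard reagent.
- The amide comes from ferulic acid by C-acylation of Meldrum's acid (C3–C4 bond) and aminolysis; the Grignard reagent comes from homovanillyl alcohol by phenol protection, Appel bromination and magnesium insertion.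
- No ring is formed: rings A and B are bought as guaiacyl units, the (E)-C1=C2 alkene is carried through from ferulic acid, and the last step removes both MOM ethers.

Key step: step 8

Remark on the chemistry: the β-dicarbonyl compounds 9, 16 and 17 exist largely as chelated enols; they are named and drawn as the diketo tautomers, as in the target SMILES, and 6 is drawn as its enol.

**Step 1**
Reactants: 1 ferulic acid
Product: 2 methoxymethyl (2E)-3-[3-methoxy-4-(methoxymethoxy)phenyl]prop-2-enoate
Conditions: MOMCl (2.5 equiv), iPr2NEt (3 equiv), CH2Cl2, 0 °C → rt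
Reagents that add atoms: chloromethyl methyl ether (MOMCl), COCCl
Why: Both acidic O–H groups (carboxylic acid and phenol) should be O-alkylated by the reactive α-chloro ether under amine base (Williamson-type alkylation), leaving the (E)-alkene untouched.

**Step 2**
Reactants: 2 methoxymethyl (2E)-3-[3-methoxy-4-(methoxymethoxy)phenyl]prop-2-enoate
Product: 3 (2E)-3-[3-methoxy-4-(methoxymethoxy)phenyl]prop-2-enoic acid
Conditions: LiOH·H2O (2 equiv), THF/H2O, rt; then 1 M HCl to pH 4, 0 °C
Reagents that add atoms: lithium hydroxide, [Li+].[OH-]
Why: Saponification by acyl–oxygen cleavage should remove only the methoxymethyl ester, since the aryl MOM acetal is inert to hydroxide and survives a brief cold acidification to pH 4.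

**Step 3**
Reactants: 3 (2E)-3-[3-methoxy-4-(methoxymethoxy)phenyl]prop-2-enoic acid; 4 Meldrum's acid (2,2-dimethyl-1,3-dioxane-4,6-dione)
Product: 6 5-{(2E)-1-hydroxy-3-[3-methoxy-4-(methoxymethoxy)phenyl]prop-2-en-1-ylidene}-2,2-dimethyl-1,3-dioxane-4,6-dione, via acyl imidazolide 5 (not isolated)
Conditions: CDI (1.1 equiv), THF, rt; then 4 (1.1 equiv), DMAP (cat.), rt; cold aq. KHSO4 wash
Reagents that add atoms: none
Why: Carbonyldiimidazole activation gives the acyl imidazolide, which should C-acylate the Meldrum's acid anion (formed by the liberated imidazole) to give the enolised acyl Meldrum's acid, the standard entry to β-keto acid derivatives.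

**Step 4**
Reactants: 6 acyl Meldrum's acid from step 3; 7 N,O-dimethylhydroxylamine hydrochloride
Product: 9 (4E)-N-methoxy-5-[3-methoxy-4-(methoxymethoxy)phenyl]-N-methyl-3-oxopent-4-enamide, via acylketene 8 (not isolated)
Conditions: 7 (1.5 equiv), pyridine (1.6 equiv), toluene, 85 °C
Reagents that add atoms: none
Why: Thermal cycloreversion of the acyl Meldrum's acid with loss of acetone and CO2 should give the acylketene, which the free alkoxyamine captures at the ketene carbon to give the β-keto Weinreb amide (aminolysis of an acyl Meldrum's acid).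

**Step 5**
Reactants: 10 homovanillyl alcohol (2-(4-hydroxy-3-methoxyphenyl)ethanol)
Product: 11 2-[3-methoxy-4-(methoxymethoxy)phenyl]ethanol
Conditions: MOMCl (1.1 equiv), K2CO3 (2 equiv), acetone, 0 °C → rt
Reagents that add atoms: chloromethyl methyl ether (MOMCl), COCCl
Why: K2CO3 deprotonates only the phenol (pKa about 10 against about 16 for the primary alcohol), so a chemoselective Williamson etherification of the phenoxide is expected.

**Step 6**
Reactants: 11 2-[3-methoxy-4-(methoxymethoxy)phenyl]ethanol
Product: 12 4-(2-bromoethyl)-2-methoxy-1-(methoxymethoxy)benzene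
Conditions: CBr4 (1.3 equiv), PPh3 (1.3 equiv), CH2Cl2, 0 °C
Reagents that add atoms: carbon tetrabromide, BrC(Br)(Br)Br
Why: The Appel reaction converts the primary alcohol into the bromide by SN2 displacement of the alkoxyphosphonium ion under essentially neutral conditions that the aryl MOM acetal tolerates.

**Step 7**
Reactants: 12 4-(2-bromoethyl)-2-methoxy-1-(methoxymethoxy)benzene
Product: 13 {2-[3-methoxy-4-(methoxymethoxy)phenyl]ethyl}magnesium bromide (titrated THF solution)
Conditions: Mg turnings (I2 cat.), THF, 35–40 °C, slow addition of 12 at high dilution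
Reagents that add atoms: magnesium, [Mg]
Why: Insertion of magnesium metal into the primary C–Br bond gives the Grignard reagent, the aryl ether and acetal being inert, and slow addition at dilution should hold back Wurtz homocoupling.

**Step 8**
Reactants: 9 (4E)-N-methoxy-5-[3-methoxy-4-(methoxymethoxy)phenyl]-N-methyl-3-oxopent-4-enamide; 13 {2-[3-methoxy-4-(methoxymethoxy)phenyl]ethyl}magnesium bromide
Product: 16 (1E)-1,7-bis[3-methoxy-4-(methoxymethoxy)phenyl]hept-1-ene-3,5-dione, via chloromagnesium enolate 14 (not isolated), via magnesium hemiaminal adduct 15 (not isolated)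
Conditions: iPrMgCl (1.05 equiv), THF, −20 °C; then 13 (2.2 equiv), −20 °C → rt; sat. aq. NH4Cl
Reagents that add atoms: none
Why: iPrMgCl removes the acidic C4 proton between the two carbonyls and gives the chelated magnesium enolate 14, in which the C3 ketone is masked as an enolate oxygen and the C1=C2 bond no longer belongs to an electrophilic enone. The homobenzylic Grignard reagent 13 then adds to the only carbonyl left, the N-methoxy-N-methyl amide at C5, and forms the C5–C6 bond; the N-methoxy/O-magnesium chelate 15 should persist until aqueous work-up, so a second addition is not expected and N,O-dimethylhydroxylamine is lost only on quench. The closest known reaction type is the Weinreb ketone synthesis run on a pre-enolised β-keto Weinreb amide to give an unsymmetrical 1,3-diketone. No ring is closed and no stereocentre remains in the product (the C5 centre of 15 is transient and racemic), and the (E)-alkene takes no part. The selectivity needed is attack at the amide carbonyl in preference to 1,2- or conjugate addition to the cinnamoyl unit; it is secured by complete enolate formation before 13 is added and by the chelating N-methoxy group, while the excess of 13 and warming to room temperature make up for the lowered electrophilicity of the enolate-conjugated amide.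

**Step 9**
Reactants: 16 (1E)-1,7-bis[3-methoxy-4-(methoxymethoxy)phenyl]hept-1-ene-3,5-dione
Product: 17 dihydrocurcumin, (1E)-1,7-bis(4-hydroxy-3-methoxyphenyl)hept-1-ene-3,5-dione
Conditions: 3 M aq. HCl, MeOH/THF, rt → 40 °C
Reagents that add atoms: none
Why: Acid-catalysed acetal cleavage with transfer of the methoxymethyl group to methanol should free both phenols, while the aryl methyl ethers, the enolised β-diketone and the (E)-alkene are stable to dilute acid.

**Compound list**

1 | ferulic acid, (2E)-3-(4-hydroxy-3-methoxyphenyl)prop-2-enoic acid | COc1cc(/C=C/C(=O)O)ccc1O | starting material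
2 | methoxymethyl (2E)-3-[3-methoxy-4-(methoxymethoxy)phenyl]prop-2-enoate | COCOC(=O)/C=C/c1ccc(OCOC)c(OC)c1 | intermediate
3 | (2E)-3-[3-methoxy-4-(methoxymethoxy)phenyl]prop-2-enoic acid | COCOc1ccc(/C=C/C(=O)O)cc1OC | intermediate
4 | Meldrum's acid, 2,2-dimethyl-1,3-dioxane-4,6-dione | CC1(C)OC(=O)CC(=O)O1 | starting material
5 | (2E)-1-(1H-imidazol-1-yl)-3-[3-methoxy-4-(methoxymethoxy)phenyl]prop-2-en-1-one (acyl imidazolide, not isolated) | COCOc1ccc(/C=C/C(=O)n2ccnc2)cc1OC | intermediate
6 | 5-{(2E)-1-hydroxy-3-[3-methoxy-4-(methoxymethoxy)phenyl]prop-2-en-1-ylidene}-2,2-dimethyl-1,3-dioxane-4,6-dione | COCOc1ccc(/C=C/C(O)=C2C(=O)OC(C)(C)OC2=O)cc1OC | intermediate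
7 | N,O-dimethylhydroxylamine hydrochloride | CNOC.Cl | starting material
8 | (4E)-5-[3-methoxy-4-(methoxymethoxy)phenyl]penta-1,4-diene-1,3-dione (acylketene, not isolated) | COCOc1ccc(/C=C/C(=O)C=C=O)cc1OC | intermediate
9 | (4E)-N-methoxy-5-[3-methoxy-4-(methoxymethoxy)phenyl]-N-methyl-3-oxopent-4-enamide | COCOc1ccc(/C=C/C(=O)CC(=O)N(C)OC)cc1OC | intermediate
10 | homovanillyl alcohol, 2-(4-hydroxy-3-methoxyphenyl)ethanol | COc1cc(CCO)ccc1O | starting material
11 | 2-[3-methoxy-4-(methoxymethoxy)phenyl]ethanol | COCOc1ccc(CCO)cc1OC | intermediate
12 | 4-(2-bromoethyl)-2-methoxy-1-(methoxymethoxy)benzene | COCOc1ccc(CCBr)cc1OC | intermediate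
13 | {2-[3-methoxy-4-(methoxymethoxy)phenyl]ethyl}magnesium bromide | COCOc1ccc(CC[Mg]Br)cc1OC | intermediate
14 | chloromagnesium (Z)-enolate of 9 at C3–C4, (E)-styryl retained (not isolated) | COCOc1ccc(/C=C/C(O[Mg]Cl)=C/C(=O)N(C)OC)cc1OC | intermediate
15 | tetrahedral adduct of 14 and 13 at C5, bearing OMgBr, N(OMe)Me and the 2-arylethyl group, racemic at C5 (not isolated) | COCOc1ccc(/C=C/C(O[Mg]Cl)=C/C(O[Mg]Br)(CCc2ccc(OCOC)c(OC)c2)N(C)OC)cc1OC | intermediate
16 | (1E)-1,7-bis[3-methoxy-4-(methoxymethoxy)phenyl]hept-1-ene-3,5-dione | COCOc1ccc(/C=C/C(=O)CC(=O)CCc2ccc(OCOC)c(OC)c2)cc1OC | intermediate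
17 | dihydrocurcumin, (1E)-1,7-bis(4-hydroxy-3-methoxyphenyl)hept-1-ene-3,5-dione | COc1cc(/C=C/C(=O)CC(=O)CCc2ccc(O)c(OC)c2)ccc1O | target

**Step count and risk**

Total step count: 9. Longest linear sequence: 6 steps (steps 1, 2, 3, 4, 8, 9 from ferulic acid); the homovanillyl branch (steps 5, 6, 7) joins at step 8.

Steps most likely to fail:

1. Step 8. The amide carbonyl of the enolate is a poor electrophile, so the addition may stall. Any amide that is not fully enolised may also suffer conjugate or ketone addition by the Grignard reagent. The fallback forms the C3–C4 bond by a Claisen-type acylation instead. It sets out from 13 and 3: the Grignard reagent 13 is added to N-methoxy-N-methylacetamide in THF at 0 °C to give the methyl ketone 4-[3-methoxy-4-(methoxymethoxy)phenyl]butan-2-one F1. Kinetic deprotonation on the methyl side with LDA in THF at −78 °C gives lithium 4-[3-methoxy-4-(methoxymethoxy)phenyl]but-1-en-2-olate F2 (two equivalents, since the product diketone consumes one). F2 is acylated by the imidazolide 5, freshly made from 3 and CDI, and the route is rejoined at 16.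

2. Step 4. The acylketene may dimerise, or the acyl Meldrum's acid may fragment, before the weakly nucleophilic alkoxyamine captures it, and the amine may add reversibly to the enone. The fallback sets out from 3. The acid is activated with CDI to the imidazolide 5, which is added at −78 °C in THF to an excess of the lithium enolate of N-methoxy-N-methylacetamide F3 (from the amide and LDA). This crossed Claisen condensation gives the β-keto Weinreb amide directly and comes back at 9, bypassing Meldrum's acid altogether.

3. Step 7. Magnesium insertion into the homobenzylic bromide may be accompanied by Wurtz homocoupling or may initiate sluggishly, giving a solution of low titre. The fallback sets out from 12 and makes the organometallic by halogen–metal exchange. A Finkelstein reaction (NaI, acetone, reflux) gives 4-(2-iodoethyl)-2-methoxy-1-(methoxymethoxy)benzene F4. Iodine–lithium exchange with tBuLi (2 equiv) in Et2O/pentane at −78 °C gives {2-[3-methoxy-4-(methoxymethoxy)phenyl]ethyl}lithium F5. Transmetalation with MgBr2·OEt2 then returns to the route at 13.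

**Further compounds**

F1 | step 8 | 4-[3-methoxy-4-(methoxymethoxy)phenyl]butan-2-one | COCOc1ccc(CCC(C)=O)cc1OC
F2 | step 8 | lithium 4-[3-methoxy-4-(methoxymethoxy)phenyl]but-1-en-2-olate | COCOc1ccc(CCC(=C)O[Li])cc1OC
F3 | step 4 | lithium enolate of N-methoxy-N-methylacetamide | C=C(O[Li])N(C)OC
F4 | step 7 | 4-(2-iodoethyl)-2-methoxy-1-(methoxymethoxy)benzene | COCOc1ccc(CCI)cc1OC
F5 | step 7 | {2-[3-methoxy-4-(methoxymethoxy)phenyl]ethyl}lithium | COCOc1ccc(CC[Li])cc1OC
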